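**Assumptions:** C1 is the ketone carbon, so the target is (2S,3S,4S) (Cα = C2, Cβ = C3, Cγ = C4). Compound 15 and the (R)-prolinol ether catalyst are bought. The C1 and C6 centres of 14 and 16 are left undefined because step 9 destroys both.

## Retrosynthetic overview

1. Target ⇒ its aryl TBS ether ⇒ (new step) ring-opening retro-carbonyl-ene of a 1-aryl-2-isopropenylcyclohexanol. This breaks ring bond C1–C6 and releases the aryl ketone and the C4 prenyl group together.
2. That carbinol ⇒ arylcerium addition to a cyclohexanone whose C6 isopropenyl group comes from Pd α-alkenylation.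
3. The cyclohexanone (all three stereocentres) ⇒ (S)-2-methyl-4-(3-methylbut-3-enyl)cyclohexenone, by trans conjugate isopropenylation (Cβ) and anti prenylation of the enolate (Cα).
4. The enone ⇒ organocatalytic Michael addition of 5-methylhex-5-enal to ethyl vinyl ketone (sets Cγ), then aldol condensation.
5. Only one ring is formed (cyclohexenone, step 4). It serves as a stereochemical template and is opened in step 9.

## Route

**Step 1**
Reactants: 1 ethyl 5-oxohexanoate; 2 methyltriphenylphosphonium bromide
Product: 3 ethyl 5-methylhex-5-enoate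
Conditions: 2, KOt-Bu, THF, 0 °C → rt
Reagents that add atoms: methyltriphenylphosphonium bromide, C[P+](c1ccccc1)(c1ccccc1)c1ccccc1.[Br-]
Why: Wittig methylenation is selective for the ketone over the ester; no stereocentre is involved.

**Step 2**
Reactants: 3 ethyl 5-methylhex-5-enoate
Product: 4 5-methylhex-5-enal
Conditions: DIBAL-H (1.05 equiv), CH2Cl2, −78 °C; Rochelle salt
Reagents that add atoms: none
Why: DIBAL half-reduction of an ester stops at the aldehyde at −78 °C through the stable aluminium hemiacetal; the isolated alkene is inert.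

**Step 3**
Reactants: 4 5-methylhex-5-enal; 5 pent-1-en-3-one (ethyl vinyl ketone)
Product: 6 (2S)-2-(3-methylbut-3-en-1-yl)-5-oxoheptanal
Conditions: (R)-2-[methoxy(diphenyl)methyl]pyrrolidine (5 mol %), ethyl 3,4-dihydroxybenzoate (20 mol %), neat, 4 °C
Reagents that add atoms: pent-1-en-3-one, C=CC(=O)CC
Why: Enamine-catalysed asymmetric Michael addition; the diarylmethyl group shields one face of the E-enamine of 4, so the enone adds to the open face and the (R)-catalyst gives the (S) α-centre (by the standard shielding model; use the (S)-catalyst if the sense proves opposite). This centre becomes C4 (Cγ) of the target.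

**Step 4**
Reactants: 6 (2S)-2-(3-methylbut-3-en-1-yl)-5-oxoheptanal
Product: 7 (4S)-2-methyl-4-(3-methylbut-3-en-1-yl)cyclohex-2-en-1-one
Conditions: LiOH (0.1 equiv), i-PrOH, rt
Reagents that add atoms: none
Why: Intramolecular aldol condensation; only the ethyl-ketone CH2 can close a six-membered ring onto the aldehyde, and mild base limits epimerisation of the aldehyde α-centre before closure.

**Step 5**
Reactants: 7 the (4S)-enone; 8 isopropenylmagnesium bromide; 9 chlorotrimethylsilane
Product: 10 trimethyl{[(3S,4S)-2-methyl-4-(3-methylbut-3-en-1-yl)-3-(prop-1-en-2-yl)cyclohex-1-en-1-yl]oxy}silane (3-isopropenyl trans to the 4-side chain)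
Conditions: CuBr·SMe2 (10 mol %), TMSCl, HMPA, THF, −78 → −40 °C; Et3N quench
Reagents that add atoms: isopropenylmagnesium bromide, CC(=C)[Mg]Br; chlorotrimethylsilane, C[Si](C)(C)Cl
Why: Copper-catalysed, TMSCl-accelerated conjugate addition enters anti to the C4 substituent (sets C3 = Cβ as S), and silylation traps the tetrasubstituted enolate regiospecifically.

**Step 6**
Reactants: 10 the TMS enol ether; 11 prenyl bromide (1-bromo-3-methylbut-2-ene)
Product: 12 (2S,3S,4S)-2-methyl-2-(3-methylbut-2-en-1-yl)-4-(3-methylbut-3-en-1-yl)-3-(prop-1-en-2-yl)cyclohexan-1-one (2-prenyl trans to 3-isopropenyl; 3-isopropenyl trans to the 4-side chain)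
Conditions: MeLi, THF, 0 °C; then prenyl bromide, HMPA, −78 → −20 °C
Reagents that add atoms: prenyl bromide, CC(C)=CCBr
Why: Regiospecific lithium enolate generation followed by SN2 C-alkylation; the electrophile enters anti to the adjacent C3 isopropenyl group (held pseudoaxial by A1,2 strain with the C2 methyl), which sets the quaternary C2 = Cα as S.

**Step 7**
Reactants: 12 the (2S,3S,4S)-ketone; 13 2-bromopropene
Product: 14 (2S,3S,4S,6RS)-2-methyl-2-(3-methylbut-2-en-1-yl)-4-(3-methylbut-3-en-1-yl)-3,6-di(prop-1-en-2-yl)cyclohexan-1-one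
Conditions: LiHMDS, Pd2(dba)3 (2.5 mol %), P(t-Bu)3 (6 mol %), toluene, rt → 50 °C; AcOH quench at −78 °C
Reagents that add atoms: 2-bromopropene, CC(Br)=C
Why: Palladium-catalysed ketone α-alkenylation (enolate cross-coupling); C6 is the only enolisable position, and the cold kinetic quench keeps the new alkene β,γ. C2 (quaternary) and C3, C4 (not α to the carbonyl) cannot epimerise.

**Step 8**
Reactants: 14 the 6-isopropenyl ketone; 15 (3-bromophenoxy)(tert-butyl)dimethylsilane
Product: 16 (1RS,2S,3S,4S,6RS)-1-{3-[(tert-butyldimethylsilyl)oxy]phenyl}-2-methyl-2-(3-methylbut-2-en-1-yl)-4-(3-methylbut-3-en-1-yl)-3,6-di(prop-1-en-2-yl)cyclohexan-1-ol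
Conditions: 15, t-BuLi, THF, −78 °C; anhydrous CeCl3; then 14, −78 → −40 °C; aq NH4Cl at −78 °C
Reagents that add atoms: (3-bromophenoxy)(tert-butyl)dimethylsilane, CC(C)(C)[Si](C)(C)Oc1cccc(Br)c1
Why: Organocerium 1,2-addition; the low basicity of the aryl cerium reagent suppresses enolisation of the acidic C6–H and favours addition to the hindered carbonyl. The cold quench avoids alkoxide retro-allylation.

**Step 9**
Reactants: 16 the 1-aryl-2-isopropenylcyclohexanol
Product: 17 (2S,3S,4S)-1-{3-[(tert-butyldimethylsilyl)oxy]phenyl}-2,7-dimethyl-2,4-bis(3-methylbut-2-en-1-yl)-3-(prop-1-en-2-yl)oct-7-en-1-one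
Conditions: mesitylene (0.02 M, degassed), 2,6-lutidine (10 mol %), 200–210 °C, sealed base-washed tube
Reagents that add atoms: none
Why: Proposed new method: a ring-opening retro-carbonyl-ene in which the carbinol O–H is delivered through a six-membered transition state to the terminal CH2 of the C6 isopropenyl group while the C1–C6 bond breaks, giving the aryl ketone (C1=O) and the prenyl alkene (C6=CMe2) regiospecifically. It should be driven by relief of congestion at the carbinol flanked by the quaternary carbon, by aryl-ketone conjugation and by entropy. Compound 16 contains only one β-hydroxy-olefin array, so the other three alkenes are not involved. C2, C3 and C4 are untouched, and ring carbon C4 becomes the acyclic (S) centre carrying the new prenyl arm and the 3-methylbut-3-enyl arm. All C1/C6 diastereomers can reach the gauche O–C1–C6–C7 geometry and so should converge. The closest known reaction type is the thermal retro-ene fragmentation of β-hydroxy olefins (reverse carbonyl-ene); it has not been shown as a deconstruction of a fully substituted 1-aryl-2-alkenylcyclohexanol to an α-quaternary aryl ketone.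

**Step 10**
Reactants: 17 the TBS ether
Product: 18 (2S,3S,4S)-1-(3-hydroxyphenyl)-2,7-dimethyl-2,4-bis(3-methylbut-2-en-1-yl)-3-(prop-1-en-2-yl)oct-7-en-1-one
Conditions: TBAF, THF, 0 °C
Reagents that add atoms: none
Why: Fluoride cleavage of the aryl silyl ether; the ketone has no α-hydrogen and the alkenes are unaffected.

## Compound list

1 | ethyl 5-oxohexanoate | CCOC(=O)CCCC(C)=O | starting material
2 | methyltriphenylphosphonium bromide | C[P+](c1ccccc1)(c1ccccc1)c1ccccc1.[Br-] | starting material
3 | ethyl 5-methylhex-5-enoate | CCOC(=O)CCCC(C)=C | intermediate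
4 | 5-methylhex-5-enal | O=CCCCC(C)=C | intermediate
5 | pent-1-en-3-one | C=CC(=O)CC | starting material
6 | (2S)-2-(3-methylbut-3-en-1-yl)-5-oxoheptanal | O=C[C@@H](CCC(C)=C)CCC(=O)CC | intermediate
7 | (4S)-2-methyl-4-(3-methylbut-3-en-1-yl)cyclohex-2-en-1-one | O=C1C(C)=C[C@@H](CCC(C)=C)CC1 | intermediate
8 | isopropenylmagnesium bromide | CC(=C)[Mg]Br | starting material
9 | chlorotrimethylsilane | C[Si](C)(C)Cl | starting material
10 | trimethyl{[(3S,4S)-2-methyl-4-(3-methylbut-3-en-1-yl)-3-(prop-1-en-2-yl)cyclohex-1-en-1-yl]oxy}silane | C[Si](C)(C)OC1=C(C)[C@H](C(C)=C)[C@@H](CCC(C)=C)CC1 | intermediate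
11 | prenyl bromide | CC(C)=CCBr | starting material
12 | (2S,3S,4S)-2-methyl-2-(3-methylbut-2-en-1-yl)-4-(3-methylbut-3-en-1-yl)-3-(prop-1-en-2-yl)cyclohexan-1-one | O=C1[C@@](C)(CC=C(C)C)[C@H](C(C)=C)[C@@H](CCC(C)=C)CC1 | intermediate
13 | 2-bromopropene | CC(Br)=C | starting material
14 | (2S,3S,4S,6RS)-2-methyl-2-(3-methylbut-2-en-1-yl)-4-(3-methylbut-3-en-1-yl)-3,6-di(prop-1-en-2-yl)cyclohexan-1-one | O=C1[C@@](C)(CC=C(C)C)[C@H](C(C)=C)[C@@H](CCC(C)=C)CC1C(C)=C | intermediate
15 | (3-bromophenoxy)(tert-butyl)dimethylsilane | CC(C)(C)[Si](C)(C)Oc1cccc(Br)c1 | starting material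
16 | (1RS,2S,3S,4S,6RS)-1-{3-[(tert-butyldimethylsilyl)oxy]phenyl}-2-methyl-2-(3-methylbut-2-en-1-yl)-4-(3-methylbut-3-en-1-yl)-3,6-di(prop-1-en-2-yl)cyclohexan-1-ol | OC1(c2cccc(O[Si](C)(C)C(C)(C)C)c2)[C@@](C)(CC=C(C)C)[C@H](C(C)=C)[C@@H](CCC(C)=C)CC1C(C)=C | intermediate
17 | (2S,3S,4S)-1-{3-[(tert-butyldimethylsilyl)oxy]phenyl}-2,7-dimethyl-2,4-bis(3-methylbut-2-en-1-yl)-3-(prop-1-en-2-yl)oct-7-en-1-one | C=C(C)CC[C@@H](CC=C(C)C)[C@@H](C(=C)C)[C@](C)(CC=C(C)C)C(=O)c1cccc(O[Si](C)(C)C(C)(C)C)c1 | intermediate
18 | (2S,3S,4S)-1-(3-hydroxyphenyl)-2,7-dimethyl-2,4-bis(3-methylbut-2-en-1-yl)-3-(prop-1-en-2-yl)oct-7-en-1-one | C=C(C)CC[C@@H](CC=C(C)C)[C@@H](C(=C)C)[C@](C)(CC=C(C)C)C(=O)c1cccc(O)c1 | target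

## Summary

Total steps: 10. Longest linear sequence: 10 (fully linear; 15 and all reagents are purchased).

Three steps most likely to fail:

1. **Step 9 (proposed new retro-ene ring opening).** Risks are a higher barrier than estimated, or thermal side reactions of the polyene. Fallback with known chemistry, from 12 and replacing steps 7–9:
   - α′-hydroxylation at C6 (KHMDS, Davis oxaziridine);
   - addition of the aryllithium from 15 with CeCl3 to give the 1-aryl-1,2-diol;
   - Pb(OAc)4 glycol cleavage to the aryl ketone–aldehyde;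
   - Wittig olefination with isopropylidenetriphenylphosphorane to give 17.

2. **Step 8 (aryl addition to the hindered, enolisable ketone 14).** Fallback: build 16 by epoxide opening instead of carbonyl addition. Convert 12 to its 6-bromo ketone (silyl enol ether, NBS), add the aryllithium and close to the 1-aryl-1,2-epoxide, then open at C6 with an isopropenyl cuprate.

3. **Step 6 (facial selectivity at the quaternary centre).** The trans-C4 chain may erode or reverse the anti-to-C3 preference. Fallback: exchange the roles of the two C2 substituents. Make the 2-prenyl enone (4 plus 7-methylocta-1,6-dien-3-one, same Michael/aldol sequence), add the isopropenyl cuprate, and quench the enolate with MeI. This gives the (2S) centre if the electrophile enters syn to C3. If selectivity is merely poor either way, the cyclic diastereomers of 12 would have to be separated by chromatography.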